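**Plan**

- Target 20 is an achiral A–B–B–A tetramer joined by three CH2 bridges. The two rings A are butyrylfilicinic rings, with ring atoms called C1 (butyryl-bearing), C2 (C–OH), C3 (CMe2), C4 (C–OH), C5 (CH2-bearing) and C6 (C=O). The two rings B are phlorobutyrophenone rings.
- Cuts: first the four O–benzyl bonds, then C4–C5 and C1–C6 in both rings A. Each ring A then falls apart into a chroman-2-one fused to ring B (C5, C6, bridge CH2, ortho-O of B) and 3,3-dimethyl-6-propylpyran-2,4-dione (C1–C4 plus the butyryl group). After that come the lactone C3 units (CH2O, Meldrum's acid), the central CH2 and the aryl–acyl bonds.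
- Enabling feature: the path C6–C5–CH2–C(ar)–C(ar)–O is six atoms long. C6 can therefore be stored as an aryl δ-lactone that acidifies C5–H and carries its own leaving group. The C2–C1–C(=O)Pr edge is an enol lactone in disguise, and quaternary C3 forbids aromatisation and any enolisation between C2 and C4.
- Forward order: ring B from phloroglucinol, the central bridge first (no unsymmetrical bridge yet that could scramble), then two lactone rings and benzylation. Both rings A are closed last and together in one double annulation, followed by hydrogenolysis.
- Stereochemistry: none to set. The transient C-3 centres of the acylated lactones vanish on enolisation.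

Key step: step 7

Remark: the target SMILES holds no stereocentre and the molecule is achiral, so no enantiomer has to be chosen; enol tautomers are written as in the target SMILES.

Step 1
Reactants: 1 phloroglucinol; 2 butyryl chloride
Product: 3 1-(2,4,6-trihydroxyphenyl)butan-1-one (phlorobutyrophenone)
Conditions: AlCl3 (3.5 equiv), CH2Cl2–PhNO2, 0 → 45 °C; aq. HCl
Reagents that add atoms: butyryl chloride CCCC(=O)Cl
Why: Friedel–Crafts C-acylation of the electron-rich benzenetriol should stop after one acyl group because the chelated aryl ketone deactivates the ring.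

Step 2
Reactants: 3 phlorobutyrophenone (two molecules); 4 formaldehyde
Product: 5 1,1'-[methylenebis(2,4,6-trihydroxybenzene-3,1-diyl)]bis(butan-1-one) (methylenebis-phlorobutyrophenone)
Conditions: 37% aq. CH2O (0.4 equiv), KOH (1 equiv), H2O, 0 °C; then 1 M HCl
Reagents that add atoms: formaldehyde C=O
Why: Base-mediated hydroxymethylation gives an ortho-quinone methide that a second phenoxide captures at carbon (the classical methylene bridging of acylphloroglucinols), and the excess of 3 should hold back higher oligomers.

Step 3
Reactants: 5 methylenebis-phlorobutyrophenone; 4 formaldehyde; 6 Meldrum's acid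
Product: 9 8,8'-methylenebis(6-butanoyl-5,7-dihydroxychroman-2-one), via bis-Meldrum adduct 7 (not isolated), via bis-lactone diacid 8 (not isolated)
Conditions: 37% aq. CH2O (2.4 equiv), Meldrum's acid (2.4 equiv), L-proline (cat.), MeCN, rt; evaporate; pyridine, 100 °C
Reagents that add atoms: formaldehyde C=O; Meldrum's acid CC1(C)OC(=O)CC(=O)O1
Why: In this Yonemitsu-type three-component condensation, methylene Meldrum's acid (Knoevenagel) is attacked by the one free ring carbon of each arene, and on heating the hydroxyl para to the butyryl group (the only one not flanking the ketone) opens the dioxanedione with loss of acetone and the malonic half-ester loses CO2, as known for phloroglucinols, aldehydes and Meldrum's acid.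

Step 4
Reactants: 9 bis-lactone tetraphenol; 10 benzyl bromide
Product: 11 8,8'-methylenebis[5,7-bis(benzyloxy)-6-butanoylchroman-2-one]
Conditions: BnBr (5 equiv), K2CO3 (6 equiv), dry DMF, 50 °C
Reagents that add atoms: benzyl bromide BrCc1ccccc1
Why: Williamson O-benzylation under anhydrous carbonate conditions masks the four remaining acidic OH groups and should leave the aryl lactones alone, since their α-CH2 is far too weakly acidic for K2CO3.

Step 5
Reactants: 12 pentan-2-one; 13 chlorotrimethylsilane
Product: 14 2-(trimethylsilyloxy)pent-1-ene
Conditions: LDA (1.05 equiv), THF, −78 °C; TMSCl, −78 °C → rt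
Reagents that add atoms: chlorotrimethylsilane C[Si](C)(C)Cl
Why: Kinetic deprotonation of the methyl ketone at CH3 followed by O-silylation gives the terminal silyl enol ether (kinetic enolate silylation).

Step 6
Reactants: 14 2-(trimethylsilyloxy)pent-1-ene; 15 dimethylmalonyl dichloride
Product: 17 3,3-dimethyl-6-propyl-2H-pyran-2,4(3H)-dione, via dioxooctanoyl chloride 16 (not isolated)
Conditions: Et2O, −78 °C → rt, no catalyst
Reagents that add atoms: dimethylmalonyl dichloride CC(C)(C(=O)Cl)C(=O)Cl
Why: C-acylation of the silyl enol ether by one acid chloride group and O-acylation of the resulting enolised β-diketone by the second is the known pyranone synthesis from silyl enol ethers and malonyl dichlorides, and the quaternary carbon stops it at the 2,4-dione.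

Step 7
Reactants: 11 tetrabenzyl bis-lactone; 17 3,3-dimethyl-6-propyl-2H-pyran-2,4(3H)-dione (two molecules react)
Product: 19 tetra-O-benzyl ether of the target (benzyl on the four oxygens flanking the two aryl ketones), via bis-acyl-lactone 18 (not isolated)
Conditions: 17 (6 equiv), THF, Ar, −78 °C; LiHMDS (6.2 equiv, syringe pump); −78 → 23 °C; 1 M HCl
Reagents that add atoms: 3,3-dimethyl-6-propyl-2H-pyran-2,4(3H)-dione CCCC1=CC(=O)C(C)(C)C(=O)O1
Why: Proposed new method: LiHMDS, kept limiting by slow addition, removes the most acidic C–H available, H-3 of each aryl δ-lactone (fixed E-ester geometry and aryloxy group, estimated about 4 pKa units below the α-CH2 of the twisted 2,6-dibenzyloxyaryl ketones), and the enolate carbon (future C5) attacks C-2 of 17, a vinylogous anhydride carbonyl, so that the pyrandione opens to the β-diketonate of 18. The diketonate carbon (future C1) then attacks the chromanone carbonyl (future C6), directly or after E1cB loss of the tethered aryloxide to an acylketene, in a 6-(enolexo)-exo-trig Dieckmann closure that frees the phenol, so that per arm two heterocycles are unzipped and one carbocycle is zipped up with two new C–C bonds and no loss of atoms. The closest known reaction types are the crossed Claisen acylation of lactone enolates by activated esters, the opening of 3,3-dialkylpyran-2,4-diones at C-2 by N- and O-nucleophiles, and the base-induced Claisen cyclisation of pyrones and polyketo esters to acylphloroglucinols. Of the selectivities needed, cross- over self-acylation rests on the excess of 17 and its better leaving group, attack at C-2 of 17 rather than C-4 or C-6 on the fact that these belong to a deactivated vinylogous ester, and C- over O-closure and Claisen over aldol mode on the reversibility of the alternatives, whereas the β-triketonate (three equivalents of base are taken up per arm) is a thermodynamic sink. The quaternary CMe2 carbon blocks enolisation between its two carbonyl groups, prevents aromatisation and should speed the closure (gem-dialkyl effect). No stereocentre results, because C-3 of 18 is configurationally labile and ends as an sp2 enol carbon.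

Step 8
Reactants: 19 tetra-O-benzyl ether of the target
Product: 20 target CNP0110234.0
Conditions: H2 (1 atm), 10% Pd/C, EtOAc–MeOH, rt
Reagents that add atoms: none
Why: Neutral hydrogenolysis of the four aryl benzyl ethers should leave enolised β-triketones, aryl ketones and diarylmethane C–C bonds intact and avoids the alkaline media in which methylene-bridged phloroglucinols exchange their halves.

**Compound list**

1 | phloroglucinol | Oc1cc(O)cc(O)c1 | starting material
2 | butyryl chloride | CCCC(=O)Cl | starting material
3 | 1-(2,4,6-trihydroxyphenyl)butan-1-one | CCCC(=O)c1c(O)cc(O)cc1O | intermediate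
4 | formaldehyde | C=O | starting material
5 | methylenebis-phlorobutyrophenone | CCCC(=O)c1c(O)cc(O)c(Cc2c(O)cc(O)c(C(=O)CCC)c2O)c1O | intermediate
6 | Meldrum's acid | CC1(C)OC(=O)CC(=O)O1 | starting material
7 | bis-Meldrum adduct (each free ring carbon of 5 carries CH2–(2,2-dimethyl-4,6-dioxo-1,3-dioxan-5-yl)), not isolated | CCCC(=O)c1c(O)c(CC2C(=O)OC(C)(C)OC2=O)c(O)c(Cc2c(O)c(CC3C(=O)OC(C)(C)OC3=O)c(O)c(C(=O)CCC)c2O)c1O | intermediate
8 | 8,8'-methylenebis(6-butanoyl-5,7-dihydroxy-2-oxochromane-3-carboxylic acid), not isolated | O=C1C(C(=O)O)Cc2c(O)c(C(=O)CCC)c(O)c(Cc3c(O)c(C(=O)CCC)c(O)c4CC(C(=O)O)C(=O)Oc34)c2O1 | intermediate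
9 | 8,8'-methylenebis(6-butanoyl-5,7-dihydroxychroman-2-one) | O=C1CCc2c(O)c(C(=O)CCC)c(O)c(Cc3c(O)c(C(=O)CCC)c(O)c4CCC(=O)Oc34)c2O1 | intermediate
10 | benzyl bromide | BrCc1ccccc1 | starting material
11 | 8,8'-methylenebis[5,7-bis(benzyloxy)-6-butanoylchroman-2-one] | O=C1CCc2c(OCc3ccccc3)c(C(=O)CCC)c(OCc4ccccc4)c(Cc5c(OCc6ccccc6)c(C(=O)CCC)c(OCc7ccccc7)c8CCC(=O)Oc58)c2O1 | intermediate
12 | pentan-2-one | CCCC(C)=O | starting material
13 | chlorotrimethylsilane | C[Si](C)(C)Cl | starting material
14 | 2-(trimethylsilyloxy)pent-1-ene | CCCC(=C)O[Si](C)(C)C | intermediate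
15 | dimethylmalonyl dichloride | CC(C)(C(=O)Cl)C(=O)Cl | starting material
16 | 2,2-dimethyl-3,5-dioxooctanoyl chloride, not isolated | CCCC(=O)CC(=O)C(C)(C)C(=O)Cl | intermediate
17 | 3,3-dimethyl-6-propyl-2H-pyran-2,4(3H)-dione | CCCC1=CC(=O)C(C)(C)C(=O)O1 | intermediate
18 | 8,8'-methylenebis[5,7-bis(benzyloxy)-6-butanoyl-3-(2,2-dimethyl-3,5-dioxooctanoyl)chroman-2-one], present as lithium enolates, C-3 labile, not isolated | O=C1C(C(=O)C(C)(C)C(=O)CC(=O)CCC)Cc2c(OCc3ccccc3)c(C(=O)CCC)c(OCc4ccccc4)c(Cc5c(OCc6ccccc6)c(C(=O)CCC)c(OCc7ccccc7)c8CC(C(=O)C(C)(C)C(=O)CC(=O)CCC)C(=O)Oc58)c2O1 | intermediate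
19 | tetra-O-benzyl ether of the target (free OH on each ring B only between the two CH2 groups) | CCCC(=O)C1=C(O)C(C)(C)C(O)=C(Cc2c(O)c(Cc3c(O)c(CC4=C(O)C(C)(C)C(O)=C(C(=O)CCC)C4=O)c(OCc5ccccc5)c(C(=O)CCC)c3OCc6ccccc6)c(OCc7ccccc7)c(C(=O)CCC)c2OCc8ccccc8)C1=O | intermediate
20 | CNP0110234.0 (methylene-bridged A–B–B–A tetramer, all acyl groups butanoyl) | CCCC(=O)C1=C(O)C(C)(C)C(O)=C(Cc2c(O)c(Cc3c(O)c(CC4=C(O)C(C)(C)C(O)=C(C(=O)CCC)C4=O)c(O)c(C(=O)CCC)c3O)c(O)c(C(=O)CCC)c2O)C1=O | target

Total step count: 8. Longest linear sequence: 6 (steps 1, 2, 3, 4, 7, 8).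

**Steps most likely to fail**

(a) Step 7.
- What may go wrong: the lactone enolate may be quenched by proton transfer from the acidic product or from the γ-CH2 of 17. The lactone units may acylate each other, the aryl ketones may be enolised and acylated, and conjugate attack at C-6 of 17 may compete.
- Fallback: this uses known chemistry, sets out from 3 and 5, and comes back at 20. The late ring construction is given up.
- Compound 3 is dearomatised by double C-methylation (MeI, NaOMe, MeOH) to butyrylfilicinic acid F1.
- Compound 5 is turned with aqueous formaldehyde and dimethylamine into the bis-Mannich base F2.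
- Warming F2 with F1 in dioxane sets free an ortho-quinone methide at each end. F1 captures it at its free ring carbon and gives 20 without protecting groups.

(b) Step 3.
- What may go wrong: formaldehyde may bridge arene to arene (oligomerisation), and a second Meldrum's acid may capture methylene Meldrum's acid.
- Lactone closure on the other ortho-oxygen may also occur. That would only change which oxygens later carry benzyl and would still converge on 20.
- Fallback: this sets out from 5 and comes back at 9. The C3 unit is brought in by a Pechmann-type hydroarylation and lactonisation with ethyl propiolate (ZnCl2, 100 °C), giving the bis-coumarin F3.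
- The two C3=C4 bonds of F3 are then saturated (H2, Pd/C, EtOAc–AcOH) to give 9.

(c) Step 6.
- What may go wrong: O-acylation of the enol ether, protodesilylation by the hydrogen chloride formed, and carbocyclisation through the second α-carbon of the ketone.
- Fallback: this sets out from 2 and comes back at 17. The lithium enolate of commercial methyl 2,2-dimethyl-3-oxobutanoate (LDA, 2 equiv; enolisable only at CH3) is acylated with 2 to give methyl 2,2-dimethyl-3,5-dioxooctanoate F4.
- F4 is closed to the enol lactone 17 by acid (conc. H2SO4, 0 °C), the usual cyclisation of 3,5-dioxo esters to pyranones.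

**Further compounds**

F1 | step 7 | butyrylfilicinic acid (2-butanoyl-3,5-dihydroxy-4,4-dimethylcyclohexa-2,5-dien-1-one) | CCCC(=O)C1=C(O)C(C)(C)C(O)=CC1=O
F2 | step 7 | bis-Mannich base of 5 (CH2NMe2 on each free ring carbon) | CCCC(=O)c1c(O)c(CN(C)C)c(O)c(Cc2c(O)c(CN(C)C)c(O)c(C(=O)CCC)c2O)c1O
F3 | step 3 | 8,8'-methylenebis(6-butanoyl-5,7-dihydroxy-2H-chromen-2-one) | O=c1ccc2c(O)c(C(=O)CCC)c(O)c(Cc3c(O)c(C(=O)CCC)c(O)c4ccc(=O)oc34)c2o1
F4 | step 6 | methyl 2,2-dimethyl-3,5-dioxooctanoate | CCCC(=O)CC(=O)C(C)(C)C(=O)OC
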